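The route rests on C3, the only stereocentre: a CH bonded to C1′ of ring B, to C4 (the benzylic CH2 of ring A) and to C2 (the CH2 that ends on O1). All three of its carbon bonds can be handled on boron. An α-lithiated phenethyl carbamate (C3 with C4 and ring A already attached) is trapped by the ring B chromenyl boronate; ring B shifts from boron to C3, and chloromethyllithium then inserts C2 into the C3–B bond. One operation thus makes C3–C1′ and C2–C3 and sets (R)-C3, without closing a ring. The precursors are a bis-silylated ring A phenethyl carbamate and a silylated 8-borylchromene.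

Key step: step 9

Remarks on the chemistry
- Assumption: 2,4-dihydroxy-6-methoxybenzaldehyde 1 is taken as a catalogue compound (otherwise it is one Vilsmeier formylation away from 5-methoxyresorcinol).
- Ring A entry: the methyl ether is brought in with 1. 2,4,6-Trihydroxybenzaldehyde would be O-methylated first at the 4-hydroxyl, not at the hydrogen-bonded 2-hydroxyl that becomes the C5 methoxy group.
- Stereochemistry: the target is (3R). (−)-Sparteine is the enantiomer needed: it removes the pro-S proton, capture by boron goes with retention, the aryl shift with inversion and the CH2 insertion with retention. This gives (R) in 20, 22, 23, 24 and 26.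
- Ring B: the bromine of 7 blocks one ortho position in the Claisen step and is the handle for boron. Boronate 16 is the limiting partner in step 9, so none is left over to be homologated by chloromethyllithium.

Step 1
Reactants: 1 2,4-dihydroxy-6-methoxybenzaldehyde
Product: 2 2-methoxy-4,6-bis(triisopropylsilyloxy)benzaldehyde
Conditions: TIPSOTf (2.4 equiv), 2,6-lutidine, CH2Cl2, 0 °C to rt
Reagents that add atoms: triisopropylsilyl trifluoromethanesulfonate, CC(C)[Si](C(C)C)(C(C)C)OS(=O)(=O)C(F)(F)F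
Why: Silylation of phenols, in which the silyl triflate is reactive enough to cap the hydroxyl hydrogen-bonded to the aldehyde as well, and the bulky silyl ethers later shield ring A from lithiation.

Step 2
Reactants: 2 2-methoxy-4,6-bis(triisopropylsilyloxy)benzaldehyde
Product: 3 2-ethenyl-1-methoxy-3,5-bis(triisopropylsilyloxy)benzene
Conditions: Ph3PCH3Br, NaN(SiMe3)2, THF, 0 °C; then 2, 0 °C to rt
Reagents that add atoms: methyltriphenylphosphonium bromide, C[P+](c1ccccc1)(c1ccccc1)c1ccccc1.[Br-]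
Why: Wittig methylenation of a non-enolisable aromatic aldehyde, with the ylide made by a non-nucleophilic amide base so that the aryl silyl ethers are not attacked.

Step 3
Reactants: 3 2-ethenyl-1-methoxy-3,5-bis(triisopropylsilyloxy)benzene
Product: 5 2-[2-methoxy-4,6-bis(triisopropylsilyloxy)phenyl]ethanol, via alkyl-9-BBN adduct 4 (not isolated)
Conditions: 9-BBN, THF, 0 °C to rt; then NaBO3·4H2O, H2O, rt
Reagents that add atoms: 9-borabicyclo[3.3.1]nonane (its boron stays only in 4), [H]B1C2CCCC1CCC2; sodium perborate tetrahydrate (oxygen), [Na+].[Na+].O[B-]1(O)OO[B-](O)(O)OO1.O.O.O.O.O.O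
Why: Anti-Markovnikov hydroboration of a styrene, in which the bulky borane should place boron on the terminal carbon, followed by mild perborate oxidation of the C–B bond that spares the aryl silyl ethers.

Step 4
Reactants: 5 2-[2-methoxy-4,6-bis(triisopropylsilyloxy)phenyl]ethanol
Product: 6 2-[2-methoxy-4,6-bis(triisopropylsilyloxy)phenyl]ethyl N,N-diisopropylcarbamate
Conditions: i-Pr2NCOCl, Et3N, CH2Cl2, reflux
Reagents that add atoms: N,N-diisopropylcarbamoyl chloride, CC(C)N(C(C)C)C(=O)Cl
Why: Carbamoylation (acyl substitution) of a primary alcohol, the standard way to O-alkyl N,N-diisopropylcarbamates, under amine-base conditions that avoid alkoxide-induced silyl migration.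

Step 5
Reactants: 7 4-bromobenzene-1,3-diol
Product: 8 2-bromo-5-(triisopropylsilyloxy)phenol
Conditions: TIPSCl (1.0 equiv), imidazole, CH2Cl2, −20 to 0 °C
Reagents that add atoms: triisopropylsilyl chloride, CC(C)[Si](Cl)(C(C)C)C(C)C
Why: Silylation of a phenol, in which the bulky chlorosilane should react at the unhindered hydroxyl para to bromine well before the hydroxyl flanked by bromine.

Step 6
Reactants: 8 2-bromo-5-(triisopropylsilyloxy)phenol; 9 3-chloro-3-methylbut-1-yne
Product: 10 1-bromo-2-[(2-methylbut-3-yn-2-yl)oxy]-4-(triisopropylsilyloxy)benzene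
Conditions: CuCl2·2H2O (cat.), DBU, MeCN, 0 °C
Reagents that add atoms: none
Why: Copper-catalysed O-alkylation of a phenol with a tertiary propargylic chloride, a mild etherification that tolerates ortho-substituted, acidic phenols and aryl silyl ethers.

Step 7
Reactants: 10 1-bromo-2-[(2-methylbut-3-yn-2-yl)oxy]-4-(triisopropylsilyloxy)benzene
Product: 14 8-bromo-2,2-dimethyl-5-(triisopropylsilyloxy)-2H-chromene, via allenyl dienone 11 (not isolated), via allenylphenol 12 (not isolated), via ortho-quinone methide 13 (not isolated)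
Conditions: o-xylene, 140 °C
Reagents that add atoms: none
Why: Aromatic propargyl Claisen rearrangement, whose [3,3] shift can end productively only at the free ortho carbon between the two oxygens (the other carries bromine), followed by enolisation, 1,5-hydrogen shift and oxa-6π electrocyclisation to the 2,2-dimethylchromene.

Step 8
Reactants: 14 8-bromo-2,2-dimethyl-5-(triisopropylsilyloxy)-2H-chromene
Product: 16 2-[2,2-dimethyl-5-(triisopropylsilyloxy)-2H-chromen-8-yl]-4,4,5,5-tetramethyl-1,3,2-dioxaborolane, via chromenyllithium 15 (not isolated)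
Conditions: n-BuLi, THF, −78 °C; then i-PrOBpin, −78 °C to rt
Reagents that add atoms: 2-isopropoxy-4,4,5,5-tetramethyl-1,3,2-dioxaborolane, CC(C)OB1OC(C)(C)C(C)(C)O1
Why: Bromine–lithium exchange followed by electrophilic borylation of the aryllithium, a standard route to aryl pinacol boronates in which the exchange at −78 °C should outrun any reaction at the chromene or the silyl ether.

Step 9
Reactants: 6 2-[2-methoxy-4,6-bis(triisopropylsilyloxy)phenyl]ethyl N,N-diisopropylcarbamate; 16 2-[2,2-dimethyl-5-(triisopropylsilyloxy)-2H-chromen-8-yl]-4,4,5,5-tetramethyl-1,3,2-dioxaborolane; 17 bromochloromethane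
Product: 22 pinacol (2R)-3-[2-methoxy-4,6-bis(triisopropylsilyloxy)phenyl]-2-[2,2-dimethyl-5-(triisopropylsilyloxy)-2H-chromen-8-yl]propylboronate, via lithiated carbamate 18 (not isolated), via boronate complex 19 (not isolated), via secondary boronic ester 20 (not isolated), via chloromethyl boronate complex 21 (not isolated)
Conditions: 6 (1.3 equiv), s-BuLi (1.25 equiv), (−)-sparteine (1.3 equiv), Et2O, −78 °C, 5 h; 16 (1.0 equiv), −78 °C, 1 h; reflux, 16 h; then THF, 17 (3 equiv), n-BuLi (2.5 equiv), −78 °C to rt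
Reagents that add atoms: none
Why: s-BuLi/(−)-sparteine, held by the carbamate carbonyl, removes the pro-S proton next to the carbamate oxygen of 6 and gives the configurationally stable (S)-lithium carbenoid 18, which adds to boron of 16 with retention to give complex 19; on warming, ring B moves from boron to C3 anti to the departing carbamate (inversion), which forms C3–C1′ and the secondary boronic ester 20. Chloromethyllithium, made in the flask from 17 and n-BuLi, then gives complex 21, in which C3 moves from boron to the CH2 carbon with retention as chloride leaves, which forms C2–C3. The closest known reaction types are the sparteine-mediated lithiation–borylation of primary alkyl carbamates with aryl boronic esters and the Matteson homologation of secondary benzylic boronic esters; no ring is closed. The single stereocentre C3 is reagent-controlled: (−)-sparteine decides which enantiotopic proton is lost, and the two stereospecific 1,2-shifts carry this through to (R)-C3. The step needs lithiation next to the carbamate oxygen in preference to the benzylic CH2 and to ring A, which the directing carbamate and the bulky, non-coordinating silyl ethers should secure, and it needs a clean aryl shift, which the ortho- and para-oxygenated, electron-rich ring B should provide.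

Step 10
Reactants: 22 pinacol (2R)-3-[2-methoxy-4,6-bis(triisopropylsilyloxy)phenyl]-2-[2,2-dimethyl-5-(triisopropylsilyloxy)-2H-chromen-8-yl]propylboronate
Product: 23 (2R)-3-[2-methoxy-4,6-bis(triisopropylsilyloxy)phenyl]-2-[2,2-dimethyl-5-(triisopropylsilyloxy)-2H-chromen-8-yl]propan-1-ol
Conditions: NaBO3·4H2O, THF/H2O, rt
Reagents that add atoms: sodium perborate tetrahydrate, [Na+].[Na+].O[B-]1(O)OO[B-](O)(O)OO1.O.O.O.O.O.O
Why: Oxidation of a primary alkyl boronic ester, in which hydroperoxide adds to boron and C2 migrates to oxygen, so C3 is untouched and the weakly basic medium should spare the silyl ethers and the chromene alkene.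

Step 11
Reactants: 23 (2R)-3-[2-methoxy-4,6-bis(triisopropylsilyloxy)phenyl]-2-[2,2-dimethyl-5-(triisopropylsilyloxy)-2H-chromen-8-yl]propan-1-ol
Product: 24 (2R)-3-[2-methoxy-4,6-bis(triisopropylsilyloxy)phenyl]-2-[2,2-dimethyl-5-(triisopropylsilyloxy)-2H-chromen-8-yl]propyl methanesulfonate
Conditions: MsCl, Et3N, CH2Cl2, 0 °C
Reagents that add atoms: methanesulfonyl chloride, CS(=O)(=O)Cl
Why: Sulfonylation of the only free hydroxyl, a primary alcohol, which installs the leaving group at C2 without touching the silyl ethers or C3.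

Step 12
Reactants: 24 (2R)-3-[2-methoxy-4,6-bis(triisopropylsilyloxy)phenyl]-2-[2,2-dimethyl-5-(triisopropylsilyloxy)-2H-chromen-8-yl]propyl methanesulfonate
Product: 26 (3R)-3-(5-hydroxy-2,2-dimethyl-2H-chromen-8-yl)-5-methoxy-3,4-dihydro-2H-chromen-7-ol, via desilylated mesylate 25 (not isolated)
Conditions: Bu4NF (3.3 equiv), THF (degassed, 0.01 M), 0 °C to rt; AcOH quench
Reagents that add atoms: none
Why: Fluoride cleaves the three aryl silyl ethers and the C8a phenoxide of 25, six atoms from C2, should displace the primary mesylate in an intramolecular Williamson etherification (6-exo-tet) that closes ring C at C2 and leaves C3 unchanged.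

Compound list
1 | 2,4-dihydroxy-6-methoxybenzaldehyde | COc1cc(O)cc(O)c1C=O | starting material
2 | 2-methoxy-4,6-bis(triisopropylsilyloxy)benzaldehyde | COc1cc(O[Si](C(C)C)(C(C)C)C(C)C)cc(O[Si](C(C)C)(C(C)C)C(C)C)c1C=O | intermediate
3 | 2-ethenyl-1-methoxy-3,5-bis(triisopropylsilyloxy)benzene | COc1cc(O[Si](C(C)C)(C(C)C)C(C)C)cc(O[Si](C(C)C)(C(C)C)C(C)C)c1C=C | intermediate
4 | 9-{2-[2-methoxy-4,6-bis(triisopropylsilyloxy)phenyl]ethyl}-9-borabicyclo[3.3.1]nonane | COc1cc(O[Si](C(C)C)(C(C)C)C(C)C)cc(O[Si](C(C)C)(C(C)C)C(C)C)c1CCB1C2CCCC1CCC2 | intermediate (not isolated)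
5 | 2-[2-methoxy-4,6-bis(triisopropylsilyloxy)phenyl]ethanol | COc1cc(O[Si](C(C)C)(C(C)C)C(C)C)cc(O[Si](C(C)C)(C(C)C)C(C)C)c1CCO | intermediate
6 | 2-[2-methoxy-4,6-bis(triisopropylsilyloxy)phenyl]ethyl N,N-diisopropylcarbamate | COc1cc(O[Si](C(C)C)(C(C)C)C(C)C)cc(O[Si](C(C)C)(C(C)C)C(C)C)c1CCOC(=O)N(C(C)C)C(C)C | intermediate
7 | 4-bromobenzene-1,3-diol | Oc1ccc(Br)c(O)c1 | starting material
8 | 2-bromo-5-(triisopropylsilyloxy)phenol | Oc1cc(O[Si](C(C)C)(C(C)C)C(C)C)ccc1Br | intermediate
9 | 3-chloro-3-methylbut-1-yne | C#CC(C)(C)Cl | starting material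
10 | 1-bromo-2-[(2-methylbut-3-yn-2-yl)oxy]-4-(triisopropylsilyloxy)benzene | C#CC(C)(C)Oc1cc(O[Si](C(C)C)(C(C)C)C(C)C)ccc1Br | intermediate
11 | 6-bromo-2-(3-methylbuta-1,2-dien-1-yl)-3-(triisopropylsilyloxy)cyclohexa-3,5-dien-1-one (racemic) | O=C1C(Br)=CC=C(O[Si](C(C)C)(C(C)C)C(C)C)C1C=C=C(C)C | intermediate (not isolated)
12 | 6-bromo-2-(3-methylbuta-1,2-dien-1-yl)-3-(triisopropylsilyloxy)phenol | Oc1c(Br)ccc(O[Si](C(C)C)(C(C)C)C(C)C)c1C=C=C(C)C | intermediate (not isolated)
13 | 6-bromo-2-(3-methylbut-2-en-1-ylidene)-3-(triisopropylsilyloxy)cyclohexa-3,5-dien-1-one | O=C1C(Br)=CC=C(O[Si](C(C)C)(C(C)C)C(C)C)C1=CC=C(C)C | intermediate (not isolated)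
14 | 8-bromo-2,2-dimethyl-5-(triisopropylsilyloxy)-2H-chromene | Brc1ccc(O[Si](C(C)C)(C(C)C)C(C)C)c2c1OC(C)(C)C=C2 | intermediate
15 | [2,2-dimethyl-5-(triisopropylsilyloxy)-2H-chromen-8-yl]lithium | [Li]c1ccc(O[Si](C(C)C)(C(C)C)C(C)C)c2c1OC(C)(C)C=C2 | intermediate (not isolated)
16 | 2-[2,2-dimethyl-5-(triisopropylsilyloxy)-2H-chromen-8-yl]-4,4,5,5-tetramethyl-1,3,2-dioxaborolane | CC1(C)OB(OC1(C)C)c1ccc(O[Si](C(C)C)(C(C)C)C(C)C)c2c1OC(C)(C)C=C2 | intermediate
17 | bromochloromethane | ClCBr | starting material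
18 | (1S)-1-lithio-2-[2-methoxy-4,6-bis(triisopropylsilyloxy)phenyl]ethyl N,N-diisopropylcarbamate, as its (−)-sparteine complex | COc1cc(O[Si](C(C)C)(C(C)C)C(C)C)cc(O[Si](C(C)C)(C(C)C)C(C)C)c1C[C@H]([Li])OC(=O)N(C(C)C)C(C)C | intermediate (not isolated)
19 | lithium boronate complex from 18 and 16, (S) at the carbon bearing boron and the carbamate | COc1cc(O[Si](C(C)C)(C(C)C)C(C)C)cc(O[Si](C(C)C)(C(C)C)C(C)C)c1C[C@@H](OC(=O)N(C(C)C)C(C)C)[B-]1(c2ccc(O[Si](C(C)C)(C(C)C)C(C)C)c3c2OC(C)(C)C=C3)OC(C)(C)C(C)(C)O1.[Li+] | intermediate (not isolated)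
20 | pinacol (1R)-2-[2-methoxy-4,6-bis(triisopropylsilyloxy)phenyl]-1-[2,2-dimethyl-5-(triisopropylsilyloxy)-2H-chromen-8-yl]ethylboronate | COc1cc(O[Si](C(C)C)(C(C)C)C(C)C)cc(O[Si](C(C)C)(C(C)C)C(C)C)c1C[C@H](c1ccc(O[Si](C(C)C)(C(C)C)C(C)C)c2c1OC(C)(C)C=C2)B1OC(C)(C)C(C)(C)O1 | intermediate (not isolated)
21 | lithium (chloromethyl)boronate complex of 20, (R) at C3 | COc1cc(O[Si](C(C)C)(C(C)C)C(C)C)cc(O[Si](C(C)C)(C(C)C)C(C)C)c1C[C@H](c1ccc(O[Si](C(C)C)(C(C)C)C(C)C)c2c1OC(C)(C)C=C2)[B-]1(CCl)OC(C)(C)C(C)(C)O1.[Li+] | intermediate (not isolated)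
22 | pinacol (2R)-3-[2-methoxy-4,6-bis(triisopropylsilyloxy)phenyl]-2-[2,2-dimethyl-5-(triisopropylsilyloxy)-2H-chromen-8-yl]propylboronate | COc1cc(O[Si](C(C)C)(C(C)C)C(C)C)cc(O[Si](C(C)C)(C(C)C)C(C)C)c1C[C@H](c1ccc(O[Si](C(C)C)(C(C)C)C(C)C)c2c1OC(C)(C)C=C2)CB1OC(C)(C)C(C)(C)O1 | intermediate
23 | (2R)-3-[2-methoxy-4,6-bis(triisopropylsilyloxy)phenyl]-2-[2,2-dimethyl-5-(triisopropylsilyloxy)-2H-chromen-8-yl]propan-1-ol | COc1cc(O[Si](C(C)C)(C(C)C)C(C)C)cc(O[Si](C(C)C)(C(C)C)C(C)C)c1C[C@H](c1ccc(O[Si](C(C)C)(C(C)C)C(C)C)c2c1OC(C)(C)C=C2)CO | intermediate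
24 | (2R)-3-[2-methoxy-4,6-bis(triisopropylsilyloxy)phenyl]-2-[2,2-dimethyl-5-(triisopropylsilyloxy)-2H-chromen-8-yl]propyl methanesulfonate | COc1cc(O[Si](C(C)C)(C(C)C)C(C)C)cc(O[Si](C(C)C)(C(C)C)C(C)C)c1C[C@H](c1ccc(O[Si](C(C)C)(C(C)C)C(C)C)c2c1OC(C)(C)C=C2)COS(C)(=O)=O | intermediate
25 | (2R)-3-(2,4-dihydroxy-6-methoxyphenyl)-2-(5-hydroxy-2,2-dimethyl-2H-chromen-8-yl)propyl methanesulfonate (present as its phenoxides) | COc1cc(O)cc(O)c1C[C@H](c1ccc(O)c2c1OC(C)(C)C=C2)COS(C)(=O)=O | intermediate (not isolated)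
26 | (3R)-3-(5-hydroxy-2,2-dimethyl-2H-chromen-8-yl)-5-methoxy-3,4-dihydro-2H-chromen-7-ol | COc1cc(O)cc2c1C[C@H](c1ccc(O)c3c1OC(C)(C)C=C3)CO2 | target

Total step count: 12.
Longest linear sequence: 8 steps (steps 1–4, then 9–12; the ring B branch, steps 5–8 and 9–12, is equally long).

Steps most likely to fail

1. Step 9. Deprotonation may occur at the benzylic CH2 or on ring A instead of next to the carbamate oxygen. The ortho-substituted aryl group may also transfer slowly from the hindered boronate complex, or the CH2 unit may insert incompletely or twice. The fallback replaces the boron chemistry by an auxiliary-controlled enolate alkylation; it sets out from 14 and 2 and comes back at 23. Bromide 14 is coupled with the Reformatsky reagent BrZnCH2CO2Et (Pd2(dba)3, XPhos, THF, 60 °C; Negishi-type coupling) to give ethyl 2-[2,2-dimethyl-5-(triisopropylsilyloxy)-2H-chromen-8-yl]acetate F1. LiOH (THF/H2O, 0 °C) gives 2-[2,2-dimethyl-5-(triisopropylsilyloxy)-2H-chromen-8-yl]acetic acid F2. Pivaloyl chloride/Et3N and then the lithium salt of (R)-4-benzyl-1,3-oxazolidin-2-one give (4R)-4-benzyl-3-{2-[2,2-dimethyl-5-(triisopropylsilyloxy)-2H-chromen-8-yl]acetyl}-1,3-oxazolidin-2-one F3. Aldehyde 2 is reduced with NaBH4 to [2-methoxy-4,6-bis(triisopropylsilyloxy)phenyl]methanol F4 and converted with PPh3/CBr4 into 2-(bromomethyl)-1-methoxy-3,5-bis(triisopropylsilyloxy)benzene F5, which is used at once. The sodium enolate of F3 (NaN(SiMe3)2, THF, −78 °C) should be alkylated by F5 on the face away from the benzyl group of the auxiliary (Evans alkylation) to give (4R)-4-benzyl-3-{(2R)-3-[2-methoxy-4,6-bis(triisopropylsilyloxy)phenyl]-2-[2,2-dimethyl-5-(triisopropylsilyloxy)-2H-chromen-8-yl]propanoyl}-1,3-oxazolidin-2-one F6. LiBH4 (THF, 0 °C) removes the auxiliary reductively and gives 23.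

2. Step 12. Once desilylated, the ring B phenoxide (para to C1′) may attack C2 through C1′ to form a spirocyclopropane, which would scramble C2 and C3. Fluoride may also displace the mesylate, or elimination across C2–C3 may occur. The fallback closes the ring under nearly neutral conditions; it sets out from 23 and comes back at 26. Bu4NF buffered with AcOH (THF, 0 °C) removes the three silyl groups and gives 2-[(2R)-3-hydroxy-2-(5-hydroxy-2,2-dimethyl-2H-chromen-8-yl)propyl]-5-methoxybenzene-1,3-diol F7. Mitsunobu cyclodehydration (PPh3, DIAD, THF, 0 °C, high dilution) should then form the O1–C2 bond through the C8a hydroxyl, the only phenol that can reach C2 in a six-membered transition state, and give 26.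

3. Step 5. Silylation may occur at the hydroxyl next to bromine or at both hydroxyls, which would give regioisomers that carry through to a wrongly fused chromene. The fallback uses a phenol whose two oxygens are already differentiated; it sets out from 9 and comes back at 14. Chloride 9 O-alkylates commercial 2-bromo-5-methoxyphenol F8 (CuCl2·2H2O cat., DBU, MeCN, 0 °C) to give 1-bromo-4-methoxy-2-[(2-methylbut-3-yn-2-yl)oxy]benzene F9. Claisen rearrangement (o-xylene, 140 °C) gives 8-bromo-5-methoxy-2,2-dimethyl-2H-chromene F10. NaSEt (DMF, 120 °C) cleaves the methyl ether to 8-bromo-2,2-dimethyl-2H-chromen-5-ol F11, and TIPSCl/imidazole (CH2Cl2, rt) gives 14.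

Further compounds
F1 | step 9 | ethyl 2-[2,2-dimethyl-5-(triisopropylsilyloxy)-2H-chromen-8-yl]acetate | CCOC(=O)Cc1ccc(O[Si](C(C)C)(C(C)C)C(C)C)c2c1OC(C)(C)C=C2
F2 | step 9 | 2-[2,2-dimethyl-5-(triisopropylsilyloxy)-2H-chromen-8-yl]acetic acid | OC(=O)Cc1ccc(O[Si](C(C)C)(C(C)C)C(C)C)c2c1OC(C)(C)C=C2
F3 | step 9 | (4R)-4-benzyl-3-{2-[2,2-dimethyl-5-(triisopropylsilyloxy)-2H-chromen-8-yl]acetyl}-1,3-oxazolidin-2-one | O=C(Cc1ccc(O[Si](C(C)C)(C(C)C)C(C)C)c2c1OC(C)(C)C=C2)N1[C@H](Cc2ccccc2)COC1=O
F4 | step 9 | [2-methoxy-4,6-bis(triisopropylsilyloxy)phenyl]methanol | COc1cc(O[Si](C(C)C)(C(C)C)C(C)C)cc(O[Si](C(C)C)(C(C)C)C(C)C)c1CO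
F5 | step 9 | 2-(bromomethyl)-1-methoxy-3,5-bis(triisopropylsilyloxy)benzene | COc1cc(O[Si](C(C)C)(C(C)C)C(C)C)cc(O[Si](C(C)C)(C(C)C)C(C)C)c1CBr
F6 | step 9 | (4R)-4-benzyl-3-{(2R)-3-[2-methoxy-4,6-bis(triisopropylsilyloxy)phenyl]-2-[2,2-dimethyl-5-(triisopropylsilyloxy)-2H-chromen-8-yl]propanoyl}-1,3-oxazolidin-2-one | COc1cc(O[Si](C(C)C)(C(C)C)C(C)C)cc(O[Si](C(C)C)(C(C)C)C(C)C)c1C[C@H](c1ccc(O[Si](C(C)C)(C(C)C)C(C)C)c2c1OC(C)(C)C=C2)C(=O)N1[C@H](Cc2ccccc2)COC1=O
F7 | step 12 | 2-[(2R)-3-hydroxy-2-(5-hydroxy-2,2-dimethyl-2H-chromen-8-yl)propyl]-5-methoxybenzene-1,3-diol | COc1cc(O)cc(O)c1C[C@H](c1ccc(O)c2c1OC(C)(C)C=C2)CO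
F8 | step 5 | 2-bromo-5-methoxyphenol | COc1ccc(Br)c(O)c1
F9 | step 5 | 1-bromo-4-methoxy-2-[(2-methylbut-3-yn-2-yl)oxy]benzene | C#CC(C)(C)Oc1cc(OC)ccc1Br
F10 | step 5 | 8-bromo-5-methoxy-2,2-dimethyl-2H-chromene | COc1ccc(Br)c2OC(C)(C)C=Cc12
F11 | step 5 | 8-bromo-2,2-dimethyl-2H-chromen-5-ol | Oc1ccc(Br)c2OC(C)(C)C=Cc12
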